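No rate constant is given, but the ratio of the two constants can be read from the maple run. There the dissolved coupling partner takes both substrates, and the racemization catalyst can turn one hand into the other.

| setting | maple | flask |
|---|---|---|
| left-handed substrate | 0.0075 M | 0.015 M |
| right-handed substrate | 0.0075 M | 0.015 M |
| solid reagent | 3 equiv | 3.00 equiv |
| racemization catalyst | 0.5 mol% | 0.5 mol% |
| remark | run made earlier |  |
| time |  | 10 d |

- maple (time / h: left-handed substrate / %, right-handed substrate / %): 2.50: 49.8, 50.1; 8.00: 48.9, 49.8; 15.0: 49.2, 50.4; 20.0: 48.4, 50.1; 30.0: 47.1, 49.8; 40.0: 45.5, 49.6; 50.0: 44.0, 49.4

(standard deviation of a reading: 0.5 percentage points)

* part of the left-handed substrate and right-handed substrate charged together that has reacted at 10 d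
* excess of left-handed product over right-handed product in the product at 10 d
* excess of right-handed substrate over left-handed substrate among what is left of the two at 10 d

- coupling partner is single-handed; left-handed substrate and right-handed substrate are mirror images of each other, charged as a racemate, each of them at the stated concentration
- as a solid, counted per litre of solution: solid reagent
- at the start none of the solid reagent is in solution
- an excess is the difference of the two amounts in percent of their sum
- an excess is below zero if the other one leads
- no earlier run changes the charge of racemization catalyst; that part of a forecast is a guess
- the handed part of coupling partner does not stay in what it makes, so the products of the two hands are mirror images too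

As long as the hands do not interconvert, both substrates meet the same coupling partner, so time and coupling partner cancel in the selectivity factor, the number of times faster the left-handed substrate is taken than the right-handed one:

selectivity factor = ln(left-handed part left) / ln(right-handed part left) = 10.6

Its zero of the scale is 1, where no excess arises. This is a rough reading, since the maple run's right-handed loss is 0.6 percentage points against a scatter of 0.5 points.

The factor ties the three answers together but does not say how far the flask gets. That takes a second number, the late left-handed slope of the maple run, 0.00318 /h. Assuming that excess solid holds this slope in the flask and that the hands stay apart, the left-handed part left at 10 d is 48.1%, and the factor makes the right-handed part 93.3%. This reckoning therefore gives 29.3% reacted, a product excess of 77.2% and a substrate excess of 32.0%.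

The forecast gives 30%, 83% and 25%, with a substrate excess lower than this reckoning's, on the ground: “That small loss could instead be slow racemization, which the data cannot separate.”

The flask gives 40.8% reacted, a product excess of 73.4% and a substrate excess of 50.4%.

    racemization catalyst → spent catalyst A (k = 1.25 × 10⁻⁵ /s)
    solid reagent ⇌ coupling partner, rate k2*(cs2 - [coupling partner]) while solid is left; crystals form when [coupling partner] > cs2 (solubility = 12.0 mM, k = 2.57 × 10⁻⁶ /s)
    coupling partner + left-handed substrate → left-handed product (k = 3.65 × 10⁻⁴ /M/s)
    coupling partner + right-handed substrate → right-handed product (k = 3.42 × 10⁻⁵ /M/s)
    2 racemization catalyst → spent catalyst B (k = 0.0991 /M/s)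
    left-handed substrate + racemization catalyst ⇌ right-handed substrate + racemization catalyst, rate k6*[racemization catalyst]*[left-handed substrate] forward; the back reaction follows from the equilibrium constant (k = 0.00811 /M/s)

At 10.0 d the flask still makes coupling partner 1.34 times as fast as it uses it up, each step taken net, and the partner stands at 0.00577 M after 0.00189 M at 1.00 d, while the flask has reacted further than the reckoned 29.3%. With 29% of the left-handed substrate left in the flask, the maple factor gives 89.0% of the right-handed one, where the flask holds 89%; the neighbour flask with 0.750 equiv of solid reagent has 42% of the left-handed substrate left, the factor gives 92.1% of the right-handed one, and that flask holds 92%.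

All runs come from a simulation on assumed constants, noise included.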